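## Retrosynthetic overview

1. The target is reached by hydrogenolysis of its tri-O-benzyl ether.
2. The pyranone ring (C) and the dihydrofuran ring (D) are closed together in one flask from an open-chain alkylidene β-keto ester: a catalyst-controlled oxa-Michael addition sets the flavanone C2, then acid triggers decarboxylation and cationic cycloetherification (benzofuran C2, trans to C3).
3. The alkylidene comes from Knoevenagel union of an A-ring tert-butyl aroylacetate (from phloroacetophenone) with a B-ring aldehyde carrying an open 1-aryl-propane-1,3-diol chain.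
4. The benzofuran C3 centre comes from an Evans syn-aldol of a B-ring arylacetyl imide with O-benzylvanillin; the imide comes from Pd α-arylation of doubly masked 5-bromoprotocatechualdehyde.
5. Ring order: aromatic rings A, B and E are purchased; rings C and D are formed simultaneously in the penultimate step.

Assumption: the epi-quinidine-derived bifunctional thiourea is taken to deliver the (2S)-chromanone; its quinine-derived pseudo-enantiomer would be used if the sense proves opposite on this substrate.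

## Route

Step 1
Reactants: 1 3-bromo-4,5-dihydroxybenzaldehyde; 2 2,2-dimethoxypropane
Product: 3 4-bromo-6-(dimethoxymethyl)-2,2-dimethyl-1,3-benzodioxole
Conditions: 2 (excess), p-TsOH·H2O (5 mol %), toluene, reflux, 4 Å MS in Soxhlet (MeOH removal); Et3N quench
Reagents that add atoms: 2,2-dimethoxypropane, COC(C)(C)OC
Why: Acid-catalysed transketalisation converts the catechol into its acetonide and, in the same pot, the aldehyde into its dimethyl acetal (acetal exchange), which also removes the deactivating formyl group while the ketal forms; no stereocentre is involved.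

Step 2
Reactants: 3 4-bromo-6-(dimethoxymethyl)-2,2-dimethyl-1,3-benzodioxole; 4 (4R)-3-acetyl-4-benzyl-1,3-oxazolidin-2-one
Product: 6 (4R)-4-benzyl-3-{[6-(dimethoxymethyl)-2,2-dimethyl-1,3-benzodioxol-4-yl]acetyl}-1,3-oxazolidin-2-one, via silyl ketene N,O-acetal 5 (not isolated)
Conditions: 4, TMSOTf, Et3N, CH2Cl2, 0 °C, pentane extraction; then 3, Pd(dba)2 (2 mol %), P(t-Bu)3 (4 mol %), ZnF2 (0.5 equiv), DMF, 80 °C
Reagents that add atoms: trimethylsilyl triflate, C[Si](C)(C)OS(=O)(=O)C(F)(F)F (supplies the Me3Si group of 5; none of it remains in 6)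
Why: Hartwig-type Pd-catalysed α-arylation of a silyl ketene N,O-acetal (ZnF2-promoted transmetalation) joins the enolate carbon to the electron-rich aryl bromide under non-basic conditions that tolerate the acetal and leave the auxiliary centre untouched.

Step 3
Reactants: 6 (4R)-4-benzyl-3-{[6-(dimethoxymethyl)-2,2-dimethyl-1,3-benzodioxol-4-yl]acetyl}-1,3-oxazolidin-2-one; 7 4-(benzyloxy)-3-methoxybenzaldehyde
Product: 9 (4R)-4-benzyl-3-{(2R,3R)-3-[4-(benzyloxy)-3-methoxyphenyl]-2-[6-(dimethoxymethyl)-2,2-dimethyl-1,3-benzodioxol-4-yl]-3-hydroxypropanoyl}-1,3-oxazolidin-2-one, via Z-boron enolate 8 (not isolated)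
Conditions: n-Bu2BOTf (1.05 equiv), i-Pr2NEt (1.3 equiv), CH2Cl2, −78 → 0 °C; 7 (1.2 equiv), −78 → 0 °C; pH 7 buffer, MeOH, 30 % H2O2, 0 °C
Reagents that add atoms: dibutylboron triflate, CCCCB(CCCC)OS(=O)(=O)C(F)(F)F (supplies the Bu2B group of 8; none of it remains in 9)
Why: Evans syn-aldol through the Z-boron enolate and a Zimmerman–Traxler transition state, in which the (R)-benzyl auxiliary shields one enolate face and so fixes the α-aryl carbon as (2R) (the later benzofuran C3); the (3R) carbinol formed alongside is lost again in step 8.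

Step 4
Reactants: 9 (4R)-4-benzyl-3-{(2R,3R)-3-[4-(benzyloxy)-3-methoxyphenyl]-2-[6-(dimethoxymethyl)-2,2-dimethyl-1,3-benzodioxol-4-yl]-3-hydroxypropanoyl}-1,3-oxazolidin-2-one
Product: 11 7-{(1R,2S)-1-[4-(benzyloxy)-3-methoxyphenyl]-1,3-dihydroxypropan-2-yl}-2,2-dimethyl-1,3-benzodioxole-5-carbaldehyde, via acetal diol 10 (not isolated)
Conditions: LiBH4, MeOH (1.1 equiv), THF, 0 °C; acetone quench; then 10 % aq. citric acid, THF, rt
Reagents that add atoms: water, O
Why: Hydride reduction of the N-acyl oxazolidinone releases the 1,3-diol without touching the α-centre (its descriptor changes from R to S only through CIP priorities), and mild aqueous acid hydrolysis of the dimethyl acetal then frees the aldehyde while the acetonide and the benzylic alcohol survive.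

Step 5
Reactants: 12 1-(2,4,6-trihydroxyphenyl)ethanone; 13 benzyl bromide
Product: 14 1-[2,4-bis(benzyloxy)-6-hydroxyphenyl]ethanone
Conditions: BnBr (2.1 equiv), K2CO3 (2.2 equiv), DMF, rt
Reagents that add atoms: benzyl bromide, BrCc1ccccc1
Why: Williamson etherification stops at the di-O-benzyl ether because the remaining ortho hydroxyl is hydrogen-bonded to the ketone and is the least nucleophilic.

Step 6
Reactants: 14 1-[2,4-bis(benzyloxy)-6-hydroxyphenyl]ethanone; 15 di-tert-butyl dicarbonate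
Product: 16 tert-butyl 3-[2,4-bis(benzyloxy)-6-hydroxyphenyl]-3-oxopropanoate
Conditions: LiHMDS (3.3 equiv), THF, −78 °C; Boc2O (1.1 equiv), −78 → −20 °C; cold 1 M HCl quench
Reagents that add atoms: di-tert-butyl dicarbonate, CC(C)(C)OC(=O)OC(=O)OC(C)(C)C
Why: Claisen-type C-acylation of the phenoxide/enolate dianion is driven by deprotonation of the β-keto ester with the third equivalent of base, and any aryl O-Boc formed is relayed to carbon by the neighbouring enolate (Baker–Venkataraman-type transfer).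

Step 7
Reactants: 11 7-{(1R,2S)-1-[4-(benzyloxy)-3-methoxyphenyl]-1,3-dihydroxypropan-2-yl}-2,2-dimethyl-1,3-benzodioxole-5-carbaldehyde; 16 tert-butyl 3-[2,4-bis(benzyloxy)-6-hydroxyphenyl]-3-oxopropanoate
Product: 17 tert-butyl 2-[2,4-bis(benzyloxy)-6-hydroxybenzoyl]-3-(7-{(1R,2S)-1-[4-(benzyloxy)-3-methoxyphenyl]-1,3-dihydroxypropan-2-yl}-2,2-dimethyl-1,3-benzodioxol-5-yl)prop-2-enoate (E/Z mixture)
Conditions: piperidine (0.2 equiv), AcOH (0.2 equiv), toluene, 4 Å MS, rt → 40 °C
Reagents that add atoms: none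
Why: Knoevenagel condensation through the piperidinium iminium gives the alkylidene β-keto ester, whose bulky tert-butyl ester and twisted 2,6-disubstituted aroyl group hold back uncatalysed ring closure; no stereocentre is touched.

Step 8
Reactants: 17 tert-butyl 2-[2,4-bis(benzyloxy)-6-hydroxybenzoyl]-3-(7-{(1R,2S)-1-[4-(benzyloxy)-3-methoxyphenyl]-1,3-dihydroxypropan-2-yl}-2,2-dimethyl-1,3-benzodioxol-5-yl)prop-2-enoate
Product: 19 (2S)-5,7-bis(benzyloxy)-2-{(2R,3S)-2-[4-(benzyloxy)-3-methoxyphenyl]-7-hydroxy-3-(hydroxymethyl)-2,3-dihydro-1-benzofuran-5-yl}-2,3-dihydro-4H-chromen-4-one, via 3-carboxylate flavanone 18 (not isolated)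
Conditions: 9-amino(9-deoxy)epi-quinidine N-[3,5-bis(trifluoromethyl)phenyl]thiourea (10 mol %), toluene/CH2Cl2, −25 °C; then p-TsOH·H2O (1.5 equiv), same flask, 75 °C
Reagents that add atoms: none
Why: Proposed new method: the bifunctional cinchona thiourea binds the β-keto ester and deprotonates the chelated phenol, so a 6-endo oxa-Michael addition closes the pyranone from one alkylidene face and sets the flavanone C2 as (S) under catalyst control (closest known reaction: thiourea-catalysed oxa-Michael cyclisation of alkylidene β-keto esters followed by acid decarboxylation); the added TsOH then cleaves the tert-butyl ester, decarboxylates the β-keto acid and ionises the p-benzyloxybenzylic alcohol to a quinone-methide-like cation that is captured 5-exo by the adjacent acetonide oxygen with loss of acetone (closest known reaction: acid-mediated phenylcoumaran closure of 1,2-diaryl-propane-1,3-diols), the untouched (S) centre from step 3 placing the aryl group trans to CH2OH and so fixing the benzofuran C2 as (R) under reversible, thermodynamic conditions.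

Step 9
Reactants: 19 (2S)-5,7-bis(benzyloxy)-2-{(2R,3S)-2-[4-(benzyloxy)-3-methoxyphenyl]-7-hydroxy-3-(hydroxymethyl)-2,3-dihydro-1-benzofuran-5-yl}-2,3-dihydro-4H-chromen-4-one
Product: 20 silyhermin B, (2S)-5,7-dihydroxy-2-[(2R,3S)-7-hydroxy-2-(4-hydroxy-3-methoxyphenyl)-3-(hydroxymethyl)-2,3-dihydro-1-benzofuran-5-yl]-2,3-dihydro-4H-chromen-4-one
Conditions: H2 (1 atm), 10 % Pd/C, EtOAc/MeOH, rt, monitored to completion
Reagents that add atoms: none
Why: Catalytic hydrogenolysis removes the three aryl benzyl ethers faster than it attacks the cyclic benzylic C–O bonds or the ketone at 1 atm, and no stereocentre is affected.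

## Compound list

1 | 3-bromo-4,5-dihydroxybenzaldehyde | O=Cc1cc(O)c(O)c(Br)c1 | starting material
2 | 2,2-dimethoxypropane | COC(C)(C)OC | starting material
3 | 4-bromo-6-(dimethoxymethyl)-2,2-dimethyl-1,3-benzodioxole | COC(OC)c1cc(Br)c2OC(C)(C)Oc2c1 | intermediate
4 | (4R)-3-acetyl-4-benzyl-1,3-oxazolidin-2-one | CC(=O)N1[C@H](Cc2ccccc2)COC1=O | starting material
5 | (4R)-4-benzyl-3-[1-(trimethylsilyloxy)ethenyl]-1,3-oxazolidin-2-one (silyl ketene N,O-acetal, not isolated) | C=C(O[Si](C)(C)C)N1[C@H](Cc2ccccc2)COC1=O | intermediate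
6 | (4R)-4-benzyl-3-{[6-(dimethoxymethyl)-2,2-dimethyl-1,3-benzodioxol-4-yl]acetyl}-1,3-oxazolidin-2-one | COC(OC)c1cc(CC(=O)N3[C@H](Cc4ccccc4)COC3=O)c2OC(C)(C)Oc2c1 | intermediate
7 | 4-(benzyloxy)-3-methoxybenzaldehyde | COc1cc(C=O)ccc1OCc1ccccc1 | starting material
8 | (Z)-dibutylboron enolate of 6 (not isolated) | CCCCB(CCCC)O/C(=C\c1cc(C(OC)OC)cc2OC(C)(C)Oc12)N1[C@H](Cc2ccccc2)COC1=O | intermediate
9 | (4R)-4-benzyl-3-{(2R,3R)-3-[4-(benzyloxy)-3-methoxyphenyl]-2-[6-(dimethoxymethyl)-2,2-dimethyl-1,3-benzodioxol-4-yl]-3-hydroxypropanoyl}-1,3-oxazolidin-2-one | O=C([C@H](c1cc(C(OC)OC)cc2OC(C)(C)Oc12)[C@@H](O)c1ccc(OCc2ccccc2)c(OC)c1)N1[C@H](Cc2ccccc2)COC1=O | intermediate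
10 | (1R,2S)-1-[4-(benzyloxy)-3-methoxyphenyl]-2-[6-(dimethoxymethyl)-2,2-dimethyl-1,3-benzodioxol-4-yl]propane-1,3-diol (not isolated) | OC[C@H](c1cc(C(OC)OC)cc2OC(C)(C)Oc12)[C@@H](O)c1ccc(OCc2ccccc2)c(OC)c1 | intermediate
11 | 7-{(1R,2S)-1-[4-(benzyloxy)-3-methoxyphenyl]-1,3-dihydroxypropan-2-yl}-2,2-dimethyl-1,3-benzodioxole-5-carbaldehyde | O=Cc1cc([C@@H](CO)[C@@H](O)c3ccc(OCc4ccccc4)c(OC)c3)c2OC(C)(C)Oc2c1 | intermediate
12 | 1-(2,4,6-trihydroxyphenyl)ethanone (phloroacetophenone) | CC(=O)c1c(O)cc(O)cc1O | starting material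
13 | benzyl bromide | BrCc1ccccc1 | starting material
14 | 1-[2,4-bis(benzyloxy)-6-hydroxyphenyl]ethanone | CC(=O)c1c(O)cc(OCc2ccccc2)cc1OCc1ccccc1 | intermediate
15 | di-tert-butyl dicarbonate | CC(C)(C)OC(=O)OC(=O)OC(C)(C)C | starting material
16 | tert-butyl 3-[2,4-bis(benzyloxy)-6-hydroxyphenyl]-3-oxopropanoate | CC(C)(C)OC(=O)CC(=O)c1c(O)cc(OCc2ccccc2)cc1OCc1ccccc1 | intermediate
17 | tert-butyl 2-[2,4-bis(benzyloxy)-6-hydroxybenzoyl]-3-(7-{(1R,2S)-1-[4-(benzyloxy)-3-methoxyphenyl]-1,3-dihydroxypropan-2-yl}-2,2-dimethyl-1,3-benzodioxol-5-yl)prop-2-enoate (E/Z mixture) | CC(C)(C)OC(=O)C(=Cc1cc([C@@H](CO)[C@@H](O)c3ccc(OCc4ccccc4)c(OC)c3)c2OC(C)(C)Oc2c1)C(=O)c1c(O)cc(OCc2ccccc2)cc1OCc1ccccc1 | intermediate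
18 | tert-butyl (2S)-5,7-bis(benzyloxy)-2-(7-{(1R,2S)-1-[4-(benzyloxy)-3-methoxyphenyl]-1,3-dihydroxypropan-2-yl}-2,2-dimethyl-1,3-benzodioxol-5-yl)-4-oxo-3,4-dihydro-2H-chromene-3-carboxylate (C3 epimers/enol, not isolated) | CC(C)(C)OC(=O)C1C(=O)c2c(OCc3ccccc3)cc(OCc3ccccc3)cc2O[C@@H]1c1cc([C@@H](CO)[C@@H](O)c3ccc(OCc4ccccc4)c(OC)c3)c2OC(C)(C)Oc2c1 | intermediate
19 | (2S)-5,7-bis(benzyloxy)-2-{(2R,3S)-2-[4-(benzyloxy)-3-methoxyphenyl]-7-hydroxy-3-(hydroxymethyl)-2,3-dihydro-1-benzofuran-5-yl}-2,3-dihydro-4H-chromen-4-one | COc1cc([C@@H]2Oc3c(O)cc([C@@H]4CC(=O)c5c(OCc6ccccc6)cc(OCc6ccccc6)cc5O4)cc3[C@H]2CO)ccc1OCc1ccccc1 | intermediate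
20 | silyhermin B, (2S)-5,7-dihydroxy-2-[(2R,3S)-7-hydroxy-2-(4-hydroxy-3-methoxyphenyl)-3-(hydroxymethyl)-2,3-dihydro-1-benzofuran-5-yl]-2,3-dihydro-4H-chromen-4-one | COc1cc([C@@H]2Oc3c(O)cc([C@@H]4CC(=O)c5c(O)cc(O)cc5O4)cc3[C@H]2CO)ccc1O | target

## Step count and risks

Total step count: 9. Longest linear sequence: 7 (steps 1, 2, 3, 4, 7, 8, 9); steps 5 and 6 form the A-ring branch.

Steps most likely to fail:

Step 8 is the most exposed. The hydroxyl-rich, 6'-benzyloxy-substituted substrate may give only modest enantiocontrol in the oxa-Michael stage, and the hot acid stage may erode the flavanone centre or lose C3 through E1 elimination. The fallback sets out from 17 and gives up catalyst control of the flavanone centre in favour of a kinetic resolution. Compound 17 is cyclised without chiral catalyst (Et3N, toluene, rt, then p-TsOH·H2O, 75 °C) to 19 together with its flavanone epimer, (2R)-5,7-bis(benzyloxy)-2-{(2R,3S)-2-[4-(benzyloxy)-3-methoxyphenyl]-7-hydroxy-3-(hydroxymethyl)-2,3-dihydro-1-benzofuran-5-yl}-2,3-dihydro-4H-chromen-4-one F1. The mixture is then submitted to asymmetric transfer hydrogenation [RuCl(p-cymene)((R,R)-TsDPEN), HCO2H/Et3N, EtOAc, rt]. This reduces only the (2R) ketone, to the cis alcohol (2R,4R)-5,7-bis(benzyloxy)-2-{(2R,3S)-2-[4-(benzyloxy)-3-methoxyphenyl]-7-hydroxy-3-(hydroxymethyl)-2,3-dihydro-1-benzofuran-5-yl}-3,4-dihydro-2H-chromen-4-ol F2, and leaves the (2S) ketone, which is separated by chromatography. The route is rejoined at 19.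

Step 2 is the second risk: arylation of an N-acetyl imide silyl enolate may stall or over-arylate. The fallback sets out from 3 and builds the arylacetyl imide by classical acylation instead. A Reformatsky–Negishi coupling with BrZnCH2CO2Et [Pd(dba)2/Q-Phos, THF, rt] gives ethyl [6-(dimethoxymethyl)-2,2-dimethyl-1,3-benzodioxol-4-yl]acetate F3. Saponification (LiOH, THF/H2O, acidified only to pH 5 to spare the acetal) gives [6-(dimethoxymethyl)-2,2-dimethyl-1,3-benzodioxol-4-yl]acetic acid F4. Activation with PivCl/Et3N (THF, −20 °C) gives [6-(dimethoxymethyl)-2,2-dimethyl-1,3-benzodioxol-4-yl]acetic pivalic anhydride F5, which acylates lithiated (R)-4-benzyl-1,3-oxazolidin-2-one. The route is rejoined at 6.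

Step 7 is the third risk: the free ortho-phenol may close the pyranone racemically during the condensation, or the hindered keto ester may react sluggishly. The fallback sets out from 16 and blocks the phenol until the chiral catalyst is present. Silylation (TBSCl, imidazole, DMF) gives tert-butyl 3-[2,4-bis(benzyloxy)-6-(tert-butyldimethylsilyloxy)phenyl]-3-oxopropanoate F6. Knoevenagel condensation with 11 (piperidine/AcOH, toluene, 4 Å MS) gives tert-butyl 2-[2,4-bis(benzyloxy)-6-(tert-butyldimethylsilyloxy)benzoyl]-3-(7-{(1R,2S)-1-[4-(benzyloxy)-3-methoxyphenyl]-1,3-dihydroxypropan-2-yl}-2,2-dimethyl-1,3-benzodioxol-5-yl)prop-2-enoate F7, which cannot cyclise. Cold desilylation (TBAF/AcOH, THF, −25 °C) releases the phenol immediately before step 8. The route is rejoined at 17.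

## Further compounds

F1 | step 8 | (2R)-5,7-bis(benzyloxy)-2-{(2R,3S)-2-[4-(benzyloxy)-3-methoxyphenyl]-7-hydroxy-3-(hydroxymethyl)-2,3-dihydro-1-benzofuran-5-yl}-2,3-dihydro-4H-chromen-4-one | COc1cc([C@@H]2Oc3c(O)cc([C@H]4CC(=O)c5c(OCc6ccccc6)cc(OCc6ccccc6)cc5O4)cc3[C@H]2CO)ccc1OCc1ccccc1
F2 | step 8 | (2R,4R)-5,7-bis(benzyloxy)-2-{(2R,3S)-2-[4-(benzyloxy)-3-methoxyphenyl]-7-hydroxy-3-(hydroxymethyl)-2,3-dihydro-1-benzofuran-5-yl}-3,4-dihydro-2H-chromen-4-ol | COc1cc([C@@H]2Oc3c(O)cc([C@H]4C[C@@H](O)c5c(OCc6ccccc6)cc(OCc6ccccc6)cc5O4)cc3[C@H]2CO)ccc1OCc1ccccc1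
F3 | step 2 | ethyl [6-(dimethoxymethyl)-2,2-dimethyl-1,3-benzodioxol-4-yl]acetate | CCOC(=O)Cc1cc(C(OC)OC)cc2OC(C)(C)Oc12
F4 | step 2 | [6-(dimethoxymethyl)-2,2-dimethyl-1,3-benzodioxol-4-yl]acetic acid | OC(=O)Cc1cc(C(OC)OC)cc2OC(C)(C)Oc12
F5 | step 2 | [6-(dimethoxymethyl)-2,2-dimethyl-1,3-benzodioxol-4-yl]acetic pivalic anhydride | CC(C)(C)C(=O)OC(=O)Cc1cc(C(OC)OC)cc2OC(C)(C)Oc12
F6 | step 7 | tert-butyl 3-[2,4-bis(benzyloxy)-6-(tert-butyldimethylsilyloxy)phenyl]-3-oxopropanoate | CC(C)(C)OC(=O)CC(=O)c1c(O[Si](C)(C)C(C)(C)C)cc(OCc2ccccc2)cc1OCc1ccccc1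
F7 | step 7 | tert-butyl 2-[2,4-bis(benzyloxy)-6-(tert-butyldimethylsilyloxy)benzoyl]-3-(7-{(1R,2S)-1-[4-(benzyloxy)-3-methoxyphenyl]-1,3-dihydroxypropan-2-yl}-2,2-dimethyl-1,3-benzodioxol-5-yl)prop-2-enoate | CC(C)(C)OC(=O)C(=Cc1cc([C@@H](CO)[C@@H](O)c3ccc(OCc4ccccc4)c(OC)c3)c2OC(C)(C)Oc2c1)C(=O)c1c(O[Si](C)(C)C(C)(C)C)cc(OCc2ccccc2)cc1OCc1ccccc1
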